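The constants of this flask are not given, so one has to be read from its own run.

the same everywhere: left-handed substrate 0.0020 M; right-handed substrate 0.0020 M
- summer: solid reagent 4 equiv; the very flask that is asked about, followed so far
- flask: solid reagent 4.00 equiv; time 3.0 min

- summer (time / s: left-handed product / %, right-handed product / %, left-handed substrate / %): 10.0: 0.5, 0, 31.1; 12.0: 0.6, 0, 30.7; 20.0: 1.4, 0.2, 29.3; 25.0: 0.9, 0, 28.4; 30.0: 0.4, 0.3, 27.3; 40.0: 1.4, 0.7, 25.4

(standard deviation of a reading: 0.5 percentage points)

* excess of left-handed product over right-handed product in the product at 20 s
* excess of left-handed product over right-handed product in the product at 3.0 min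
* part of the left-handed substrate and right-handed substrate charged together that has reacted at 3.0 min

- partner is single-handed; left-handed substrate and right-handed substrate are mirror images of each other, charged as a racemate, each of them at the stated concentration
- solid reagent is a solid; its amount is given per volume of the solution
- at the start none of the solid reagent is in solution
- an excess is the difference of the two amounts in percent of their sum
- what has gone into achiral form counts as reacted
- an excess is below zero if the other one leads
- the handed part of partner does not stay in what it makes, so the products of the two hands are mirror images too

From 10.0 s to 40.0 s, left-handed substrate loses 5.7 percentage points. Taking the mirror-image hand as equal, the pair loses 11 points, more than the 2.1 points of product read at 40.0 s. So this reckoning puts [left-handed substrate] itself in the rate of the loss and brackets cb by its order. A straight line (zero order) reaches zero left-handed substrate at 2.89 min, before 3.0 min, which this reckoning takes as the upper end of cb, 100%. Second order leaves 13.7% of each hand, which this reckoning takes as the lower end of cb, 72.6%. First order tightens this: 0.00675 s⁻¹ is the drain constant, the share of [left-handed substrate] lost per second, a reading with the scatter of 0.5 points. It leaves 9.87% per hand, so cb is 80.3%. The product readings at 40.0 s part the hands by 0.7 points against 25.4% of left-handed substrate read then, so this reckoning keeps the hands level and holds eb at ea.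

The forecast gives ea 50% (15% to 80%), eb 30% (0% to 60%) and cb 65% (45% to 85%), on the ground: “Depletion of the faster hand should erode the excess”. Its cb stands below the bracket, and its eb stands below its ea, where this reckoning holds the two equal.

The flask gives ea 51.7%, eb 51.5% and cb 79.2%, with 10.4% of left-handed substrate and 10.4% of right-handed substrate against the 9.87% from the drain constant.

    right-handed substrate ⇌ achiral form (K = 1.10, k = 0.260 s⁻¹)
    left-handed substrate ⇌ achiral form (K = 1.10, k = 0.260 s⁻¹)
    solid reagent ⇌ partner, rate k3*(cs3 - [partner]) while solid is left; crystals form when [partner] > cs3 (solubility = 1.00 mM, k = 0.0140 s⁻¹)
    achiral form → waste (k = 0.0160 s⁻¹)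
    2 partner → homo dimer (k = 11.0 M⁻¹ s⁻¹)
    partner + left-handed substrate → left-handed product (k = 4.40 M⁻¹ s⁻¹)
    partner + right-handed substrate → right-handed product (k = 1.40 M⁻¹ s⁻¹)

In the flask at 3.00 min, left-handed substrate enters achiral form 120 times as fast as it enters left-handed product, forward rates alone. Its half-life by that forward step, 2.7 s at 1.11 min, is short against 3.0 min, and at 3.00 min the two hands of this dynamic kinetic resolution stand level.

For the neighbour with 1.60 equiv of solid reagent, the drain constant holds no term for the solid and again gives cb 80.3%. That flask computes to 79.2%, with 10.4% of left-handed substrate.

(The numbers in the tables come from a simulation on assumed constants, noise included.)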